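**Seeking constants.** Look first for a constant in the gamma run, which is the very flask asked about, followed so far. In it the starting complex exchanges with the incoming ligand, and the readings show the complex with one exchanged falling after an early high.

- gamma: starting complex 0.019 M; incoming ligand 0.076 M; temperature 5 °C; the very flask that is asked about, followed so far
- flask: starting complex 0.019 M; incoming ligand 0.0760 M; temperature 5 °C; time 5.0 d

gamma run (percent of the starting complex charged)

| time / h | complex with one exchanged / % | starting complex / % |
|---|---|---|
| 6.00 | 26.8 | 53.1 |
| 12.0 | 18.8 | 47.6 |
| 30.0 | 11.7 | 40.7 |
| 72.0 | 9.4 | 35.3 |

(each reading ± 0.5 percentage points)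

- winter: change nothing and wait 2.5 d more
- midnight: at 5.0 d add incoming ligand, 100 % of the amount charged, then wait 2.5 d
- spring: at 5.0 d raise the temperature by 10 K, then wait 2.5 d
- summer: at 5.0 d take out 90 % of the complex with one exchanged then present, then wait 2.5 d

- complex with one exchanged that was removed still counts
- additions bring no volume worth counting
- the earlier runs do not show what temperature does; that part of a forecast is a guess

* complex with one exchanged, in percent of the starting complex first charged, at 5.0 d
* which option adds most complex with one exchanged ("none" when 2 percentage points or less is all one gets) (winter / midnight / spring / summer / none)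
* complex with one exchanged present, with what was taken out counted in, in percent of the starting complex first charged, after winter
* complex with one exchanged present, with what was taken out counted in, in percent of the starting complex first charged, after midnight

**Bench rule.** At the bench you keep the last value of a reading that has stopped moving. The excess of the complex with one exchanged over its last reading halves in about 6.75 h, and the last reading lies 10.7 such half-lives in. So I commit to 9.4 % at 5.0 d, and to the same after winter.

**Its border.** At 12.0 h, 1.78 half-lives in, the rule fails, and it cannot describe a flask you disturb. So freeze something else: the disproportionation quotient D, the square of the complex with one exchanged over the starting complex times the gap in the readings, which I take to be further exchanged forms. For a gap that holds the next exchanged form and nothing else, the ligands cancel between the two successive exchanges, so D is then free of the ligand concentrations. Any later form in the gap brings a dependence on them back, so I use D as an approximation. It falls from 0.221 at 12.0 h to 0.0453 at 72.0 h, a reading that carries the scatter.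

**Reckoning the options.** In summer, suppose the starting complex and the gap each give up half of what is removed. D then refills the complex with one exchanged to 8.47 %, a gain of 7.5 percentage points. At midnight, added ligand should lower the starting complex, already less than the gap. Guessing 17.6 % of it, D gives 7.63 %. Spring stays a guess. I choose summer.

**The forecast.** It gives 8.8 % (8 % to 9.4 %), a little lower than mine, then 8.7 % after winter and 7.1 % after midnight, and of summer it says “This is the best option”.

**The flask.** It gives 9.57 % at 5.0 d, 9.56 % after winter and 7.51 % after midnight. The best option is summer, with a gain of 7.7 points.

    starting complex + incoming ligand ⇌ leaving ligand + complex with one exchanged (K = 0.220, k = 5.00 L mol⁻¹ h⁻¹, Ea = 48.0 kJ mol⁻¹, ΔH = −67.0 kJ mol⁻¹)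
    complex with one exchanged + incoming ligand ⇌ leaving ligand + complex with two exchanged (K = 4.40, k = 3.30 L mol⁻¹ h⁻¹, Ea = 64.0 kJ mol⁻¹, ΔH = −71.0 kJ mol⁻¹)
    complex with two exchanged + incoming ligand ⇌ leaving ligand + complex with three exchanged (K = 0.0520, k = 6.30 L mol⁻¹ h⁻¹, Ea = 66.0 kJ mol⁻¹, ΔH = −33.0 kJ mol⁻¹)
    incoming ligand ⇌ dormant form (K = 0.820, k = 0.580 h⁻¹, Ea = 91.0 kJ mol⁻¹, ΔH = 1.00 kJ mol⁻¹)
    (constants at 5 °C)

**Standing still.** The slowest mode of this flask has a half-life of 10.9 h at 120 h, short against 5.0 d, and the second exchange then runs backward at 99.9 % of its forward rate. So this flask is in balance by then, and left ten times as long it holds 9.56 %.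

**A second flask.** The neighbour charged with 0.0047 M of starting complex ends with 5.19 % of it and 90.4 % in the two further exchanged forms, so D gives 4.61 % of complex with one exchanged. The computed value is 4.43 %.

(The earlier runs and the new flask stem from a simulated flask on assumed constants, noise included.)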